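The plan cuts the benzene ring of the indole at C3a–C4 and C7–C7a. The fragment C4(H)–C5(Br)–C6(Br)–C7(H) is the carbon backbone of 3,4-dibromothiophene, and C3a (carbon-substituted) and C7a (nitrogen-substituted) are the two carbons of an ynamide. In one operation, [4+2] cycloaddition of 3,4-dibromothiophene 1,1-dioxide to an N-Boc-N-methyl ynamide bearing a 2-silyloxyethyl chain, followed by loss of SO2, should deliver the tetrasubstituted benzene ring as a single isomer with nitrogen and side chain ortho to each other. Oxidation of the chain and lactamisation then give the oxindole, and a Vilsmeier bromoformylation installs the C2 bromine and the C3 aldehyde.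

Key step: step 4

Remark: the target has no stereocentre; the tert-butyldimethylsilyl ether of but-3-yn-1-ol is taken as a purchased compound (it is otherwise one routine silylation away from the alcohol).

Step 1
Reactants: 1 3,4-dibromothiophene
Product: 2 3,4-dibromothiophene 1,1-dioxide
Conditions: H2O2·urea, (CF3CO)2O, MeCN, 0 °C to rt
Reagents that add atoms: trifluoroperacetic acid, OOC(=O)C(F)(F)F (formed in the flask from hydrogen peroxide–urea, OO.NC(N)=O, and trifluoroacetic anhydride, O=C(OC(=O)C(F)(F)F)C(F)(F)F)
Why: Electrophilic S-oxidation by trifluoroperacetic acid, a peracid strong enough for a thiophene deactivated by two bromines, should run through to the sulfone because the intermediate sulfoxide is oxidised faster than 1, and halogenated 3,4-disubstituted thiophene dioxides are isolable solids.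

Step 2
Reactants: 3 tert-butyl(but-3-yn-1-yloxy)dimethylsilane
Product: 4 (4-bromobut-3-yn-1-yloxy)(tert-butyl)dimethylsilane
Conditions: NBS, AgNO3 (10 mol%), acetone, rt, dark
Reagents that add atoms: N-bromosuccinimide, O=C1CCC(=O)N1Br
Why: Silver-catalysed electrophilic bromination of the terminal alkyne via its silver acetylide is a standard entry to 1-bromoalkynes and leaves the silyl ether untouched.

Step 3
Reactants: 4 (4-bromobut-3-yn-1-yloxy)(tert-butyl)dimethylsilane; 5 tert-butyl N-methylcarbamate
Product: 6 tert-butyl N-[4-(tert-butyldimethylsilyloxy)but-1-yn-1-yl]-N-methylcarbamate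
Conditions: CuSO4·5H2O (15 mol%), 1,10-phenanthroline (30 mol%), K3PO4, PhMe, 75 °C
Reagents that add atoms: none
Why: Copper-catalysed N-alkynylation (Ullmann–Goldberg-type amidation of a bromoalkyne) is established for tert-butyl carbamates under phosphate/phenanthroline conditions, and the moderate temperature should spare the N-Boc ynamide.

Step 4
Reactants: 2 3,4-dibromothiophene 1,1-dioxide; 6 tert-butyl N-[4-(tert-butyldimethylsilyloxy)but-1-yn-1-yl]-N-methylcarbamate
Product: 8 tert-butyl N-[4,5-dibromo-2-[2-(tert-butyldimethylsilyloxy)ethyl]phenyl]-N-methylcarbamate, via bridged sulfone adduct 7 (not isolated)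
Conditions: PhMe, 2,6-di-tert-butyl-4-methylpyridine (10 mol%), 90 °C, Ar sweep, 2 added in portions
Reagents that add atoms: none
Why: Proposed new method: the electron-poor diene of 2 should add across the electron-rich triple bond of 6 in an inverse-electron-demand Diels–Alder reaction, concerted but asynchronous with the chain-bearing alkyne carbon bonding first, to give the 7-thiabicyclo[2.2.1]heptadiene dioxide 7, which loses SO2 by thermally allowed cheletropic extrusion and is aromatic at once without any oxidant. The closest known reaction type is the benzannulation of halogenated thiophene 1,1-dioxides with ordinary alkynes, and the new element is the use of an ynamide as the two-carbon partner. The only ring formed, the benzene ring, is closed by this intermolecular [4+2] cycloaddition, which makes the C3a–C4 and C7–C7a bonds of the later indole in one event. No stereocentre has to be controlled, since the two bridgehead centres of 7 are held syn by the bicycle and vanish on aromatisation, and no regiochemistry either, since the symmetrical diene can give only one arene. The selectivity needed is [4+2] addition over stepwise [2+2] addition, over addition–elimination at the bromine-bearing carbons and over dimerisation of 2; the carbamate should secure it by damping the ynamide to a dienophile that is not a free nucleophile, and the two bromines by lowering the diene LUMO. The hindered pyridine and the argon sweep are there to keep acid derived from SO2 from cyclising the N-Boc ynamide to an oxazolone.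

Step 5
Reactants: 8 tert-butyl N-[4,5-dibromo-2-[2-(tert-butyldimethylsilyloxy)ethyl]phenyl]-N-methylcarbamate
Product: 9 tert-butyl N-[4,5-dibromo-2-(2-hydroxyethyl)phenyl]-N-methylcarbamate
Conditions: TBAF, AcOH, THF, rt
Reagents that add atoms: none
Why: Fluoride-induced cleavage of the Si–O bond (silyl ether deprotection) is selective for the silyl group, and the acetic acid buffer keeps the liberated alkoxide from attacking the neighbouring carbamate.

Step 6
Reactants: 9 tert-butyl N-[4,5-dibromo-2-(2-hydroxyethyl)phenyl]-N-methylcarbamate
Product: 11 2-[4,5-dibromo-2-[(tert-butoxycarbonyl)(methyl)amino]phenyl]acetic acid, via arylacetaldehyde 10 (not isolated)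
Conditions: TEMPO (20 mol%), PhI(OAc)2 (2.2 equiv), MeCN/H2O (1:1), rt
Reagents that add atoms: water, O
Why: Oxoammonium-mediated (TEMPO) oxidation takes the primary alcohol to aldehyde 10, whose hydrate is oxidised on to the acid under conditions mild enough for the Boc group and the aryl bromides.

Step 7
Reactants: 11 2-[4,5-dibromo-2-[(tert-butoxycarbonyl)(methyl)amino]phenyl]acetic acid
Product: 13 5,6-dibromo-1-methylindolin-2-one, via amino acid 12 (not isolated)
Conditions: CF3CO2H, CH2Cl2, rt; then PhMe, 80 °C
Reagents that add atoms: none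
Why: Acidolysis of the Boc group (loss of isobutene and CO2) frees the N-methylaniline 12, which should close onto the neighbouring carboxyl group by acid-catalysed 5-exo-trig lactamisation, a ring closure that 2-aminophenylacetic acids undergo readily.

Step 8
Reactants: 13 5,6-dibromo-1-methylindolin-2-one
Product: 15 2,5,6-tribromo-1-methylindole-3-carbaldehyde, via iminium bromide 14 (not isolated)
Conditions: POBr3, DMF, CHCl3, 0 °C to 60 °C; then H2O
Reagents that add atoms: phosphoryl bromide, O=P(Br)(Br)Br; N,N-dimethylformamide, CN(C)C=O; water, O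
Why: In this Vilsmeier–Haack haloformylation the bromoiminium salt from DMF and POBr3 formylates the enolisable C3 position, activation of the vinylogous amide oxygen then replaces it by bromide with aromatisation to the indole, and water hydrolyses iminium salt 14 to the aldehyde, a conversion well known for N-alkyl oxindoles.

Compound list
1 | 3,4-dibromothiophene | Brc1cscc1Br | starting material
2 | 3,4-dibromothiophene 1,1-dioxide | O=S1(=O)C=C(Br)C(Br)=C1 | intermediate
3 | tert-butyl(but-3-yn-1-yloxy)dimethylsilane | C#CCCO[Si](C)(C)C(C)(C)C | starting material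
4 | (4-bromobut-3-yn-1-yloxy)(tert-butyl)dimethylsilane | BrC#CCCO[Si](C)(C)C(C)(C)C | intermediate
5 | tert-butyl N-methylcarbamate | CNC(=O)OC(C)(C)C | starting material
6 | tert-butyl N-[4-(tert-butyldimethylsilyloxy)but-1-yn-1-yl]-N-methylcarbamate | CN(C#CCCO[Si](C)(C)C(C)(C)C)C(=O)OC(C)(C)C | intermediate
7 | tert-butyl N-[5,6-dibromo-3-[2-(tert-butyldimethylsilyloxy)ethyl]-7,7-dioxo-7-thiabicyclo[2.2.1]hepta-2,5-dien-2-yl]-N-methylcarbamate (racemic; bridgehead configuration fixed by the bicycle) | CN(C(=O)OC(C)(C)C)C1=C(CCO[Si](C)(C)C(C)(C)C)C2C(Br)=C(Br)C1S2(=O)=O | intermediate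
8 | tert-butyl N-[4,5-dibromo-2-[2-(tert-butyldimethylsilyloxy)ethyl]phenyl]-N-methylcarbamate | CN(C(=O)OC(C)(C)C)c1cc(Br)c(Br)cc1CCO[Si](C)(C)C(C)(C)C | intermediate
9 | tert-butyl N-[4,5-dibromo-2-(2-hydroxyethyl)phenyl]-N-methylcarbamate | CN(C(=O)OC(C)(C)C)c1cc(Br)c(Br)cc1CCO | intermediate
10 | tert-butyl N-[4,5-dibromo-2-(2-oxoethyl)phenyl]-N-methylcarbamate | CN(C(=O)OC(C)(C)C)c1cc(Br)c(Br)cc1CC=O | intermediate
11 | 2-[4,5-dibromo-2-[(tert-butoxycarbonyl)(methyl)amino]phenyl]acetic acid | CN(C(=O)OC(C)(C)C)c1cc(Br)c(Br)cc1CC(=O)O | intermediate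
12 | 2-[4,5-dibromo-2-(methylamino)phenyl]acetic acid | CNc1cc(Br)c(Br)cc1CC(=O)O | intermediate
13 | 5,6-dibromo-1-methylindolin-2-one | CN1C(=O)Cc2cc(Br)c(Br)cc21 | intermediate
14 | N-[(2,5,6-tribromo-1-methylindol-3-yl)methylidene]-N-methylmethanaminium bromide | C[N+](C)=Cc1c(Br)n(C)c2cc(Br)c(Br)cc12.[Br-] | intermediate
15 | 2,5,6-tribromo-1-methylindole-3-carbaldehyde | Cn1c(Br)c(C=O)c2cc(Br)c(Br)cc21 | target

Total step count: 8. Longest linear sequence: 7 steps (steps 2 to 8, from silyl ether 3 to target 15); step 1 is a one-step side branch that joins at step 4.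

Steps most likely to fail

1. Step 4 (new method). The ynamide may react as a nucleophile instead of a dienophile, giving stepwise [2+2] addition or displacement of bromide. It may also be lost to acid-induced cyclisation with loss of isobutene, or the sulfone may dimerise before cycloaddition. Fallback, using known chemistry only and bringing the nitrogen in by nitration instead of by the alkyne: it sets out from sulfone 2 and rejoins the route at target 15.
   - Sulfone 2 is heated with the plain terminal alkyne 3 (xylene, 130 °C), the established alkyne benzannulation of halogenated thiophene dioxides. Through 5,6-dibromo-2-[2-(tert-butyldimethylsilyloxy)ethyl]-7-thiabicyclo[2.2.1]hepta-2,5-diene 7,7-dioxide F1 and loss of SO2 this should give tert-butyl[2-(3,4-dibromophenyl)ethoxy]dimethylsilane F2.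
   - Jones oxidation (CrO3, H2SO4, acetone, 0 °C) cleaves the silyl ether to 2-(3,4-dibromophenyl)ethanol F3 and oxidises it through 2-(3,4-dibromophenyl)acetaldehyde F4 to 2-(3,4-dibromophenyl)acetic acid F5.
   - Nitration (HNO3, H2SO4, 0 °C) should go ortho to the CH2 group and para to a bromine, giving 2-(4,5-dibromo-2-nitrophenyl)acetic acid F6.
   - Fe in AcOH (80 °C) reduces this to 2-(2-amino-4,5-dibromophenyl)acetic acid F7, which lactamises in the pot to 5,6-dibromoindolin-2-one F8.
   - Vilsmeier–Haack bromoformylation as in step 8 (POBr3, DMF, CHCl3; then H2O) passes through N-[(2,5,6-tribromo-1H-indol-3-yl)methylidene]-N-methylmethanaminium bromide F9 to 2,5,6-tribromo-1H-indole-3-carbaldehyde F10.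
   - N-Methylation of the acidic indole N–H (MeI, K2CO3, DMF, rt) gives target 15.

2. Step 3. Coupling of the acyclic carbamate may be sluggish, so that oxidative homocoupling of the bromoalkyne or copper-promoted cyclisation of the N-Boc ynamide at 75 °C takes over. Fallback, an oxidative N-alkynylation at room temperature that needs neither the bromoalkyne nor heating: it sets out from alkyne 3 and rejoins at ynamide 6. Alkyne 3 is converted (CuI, aqueous NH3, EtOH, rt) into [4-(tert-butyldimethylsilyloxy)but-1-yn-1-yl]copper F11. This is collected and stirred with an excess of carbamate 5 (TMEDA, O2 at 1 atm, MeCN, rt) to give 6.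

3. Step 8. The haloformylation may stop at the 3-(dimethylaminomethylene) lactam, because the oxygen-to-bromine exchange needs more heat than the C-formylation, and forcing it may erode the material. Fallback, separating the two events and reversing their order: it sets out from oxindole 13 and rejoins at target 15. Deoxybromination of the lactam (POBr3, imidazole, ClCH2CH2Cl, 80 °C) should give 2,5,6-tribromo-1-methylindole F12. Rieche formylation at the free C3 position (Cl2CHOMe, TiCl4, CH2Cl2, −78 to 0 °C) then passes through 2,5,6-tribromo-3-[chloro(methoxy)methyl]-1-methylindole F13, which aqueous work-up hydrolyses to 15.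

Further compounds
F1 | step 4 | 5,6-dibromo-2-[2-(tert-butyldimethylsilyloxy)ethyl]-7-thiabicyclo[2.2.1]hepta-2,5-diene 7,7-dioxide (racemic) | O=S1(=O)C2C=C(CCO[Si](C)(C)C(C)(C)C)C1C(Br)=C2Br
F2 | step 4 | tert-butyl[2-(3,4-dibromophenyl)ethoxy]dimethylsilane | CC(C)(C)[Si](C)(C)OCCc1ccc(Br)c(Br)c1
F3 | step 4 | 2-(3,4-dibromophenyl)ethanol | OCCc1ccc(Br)c(Br)c1
F4 | step 4 | 2-(3,4-dibromophenyl)acetaldehyde | O=CCc1ccc(Br)c(Br)c1
F5 | step 4 | 2-(3,4-dibromophenyl)acetic acid | OC(=O)Cc1ccc(Br)c(Br)c1
F6 | step 4 | 2-(4,5-dibromo-2-nitrophenyl)acetic acid | OC(=O)Cc1cc(Br)c(Br)cc1[N+](=O)[O-]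
F7 | step 4 | 2-(2-amino-4,5-dibromophenyl)acetic acid | Nc1cc(Br)c(Br)cc1CC(=O)O
F8 | step 4 | 5,6-dibromoindolin-2-one | O=C1Cc2cc(Br)c(Br)cc2N1
F9 | step 4 | N-[(2,5,6-tribromo-1H-indol-3-yl)methylidene]-N-methylmethanaminium bromide | C[N+](C)=Cc1c(Br)[nH]c2cc(Br)c(Br)cc12.[Br-]
F10 | step 4 | 2,5,6-tribromo-1H-indole-3-carbaldehyde | O=Cc1c(Br)[nH]c2cc(Br)c(Br)cc12
F11 | step 3 | [4-(tert-butyldimethylsilyloxy)but-1-yn-1-yl]copper | [Cu]C#CCCO[Si](C)(C)C(C)(C)C
F12 | step 8 | 2,5,6-tribromo-1-methylindole | Cn1c(Br)cc2cc(Br)c(Br)cc21
F13 | step 8 | 2,5,6-tribromo-3-[chloro(methoxy)methyl]-1-methylindole (racemic) | COC(Cl)c1c(Br)n(C)c2cc(Br)c(Br)cc12
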